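Ring A of the chroman (C4a, C5, C6, C7, C8, C8a) bears oxygen at C6 and at C8a in a para relationship. This is the hallmark of a 4-methoxyphenol made by Dötz benzannulation, so this ring is disconnected completely. In one operation a chromium methoxy(1-methoxyvinyl)carbene, one of its CO ligands and a terminal alkyne forge C5–C6, C4a–C8a and C8–C8a and deliver the aromatic ring with the O1 hydroxyl in place. The alkyne partner is a silyl-protected (S)-2-arylpent-4-yn-1-ol. It already carries ring B as a dibenzyl hydroquinone and the only stereocentre, set by Evans propargylation. Directed C8 formylation, Mitsunobu closure, Baeyer–Villiger oxidation and debenzylation–oxidation complete the target.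

Key step: step 11

Remark: the target SMILES is read as 3S (C2 > ring B carbon > C4 > H). Chroman numbering is used for ring A atoms at every stage. Chromium carbonyls are written in SMILES with Cr=C=O bonds, and the η6 complex 22 is written as arene and Cr(CO)3 joined by a dot.

Step 1
Reactants: 1 2,3-dimethoxyphenol
Product: 2 2,3-dimethoxy-1,4-benzoquinone
Conditions: (KSO3)2NO (2.2 equiv), KH2PO4, H2O/acetone, 0 °C → rt
Reagents that add atoms: potassium nitrosodisulfonate (KSO3)2NO, [K+].[K+].[O]N(S(=O)(=O)[O-])S(=O)(=O)[O-]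
Why: Teuber oxidation: one nitroxyl radical removes the phenolic hydrogen and a second one bonds through oxygen to the open para carbon, whose collapse gives the p-quinone with both methoxy groups untouched.

Step 2
Reactants: 2 2,3-dimethoxy-1,4-benzoquinone
Product: 4 1,4-bis(benzyloxy)-2,3-dimethoxybenzene, via 2,3-dimethoxyhydroquinone 3 (not isolated)
Conditions: Na2S2O4, EtOAc/H2O, rt; crude, then BnBr, K2CO3, DMF, 60 °C, argon
Reagents that add atoms: benzyl bromide, BrCc1ccccc1
Why: Dithionite reduction of the quinone and double Williamson etherification of the crude hydroquinone should install both benzyl groups, chosen because they fall off under neutral hydrogenolysis in the last step.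

Step 3
Reactants: 4 1,4-bis(benzyloxy)-2,3-dimethoxybenzene
Product: 5 1-bromo-2,5-bis(benzyloxy)-3,4-dimethoxybenzene
Conditions: NBS (1.0 equiv), MeCN, dark, 0 °C → rt
Reagents that add atoms: N-bromosuccinimide, O=C1CCC(=O)N1Br
Why: Electrophilic aromatic bromination: the two ring C–H positions of symmetric 4 are equivalent and strongly activated, so one equivalent of NBS in a polar solvent should give a single monobromide without benzylic radical bromination.

Step 4
Reactants: 5 1-bromo-2,5-bis(benzyloxy)-3,4-dimethoxybenzene; 6 (2-tert-butoxy-2-oxoethyl)zinc chloride (commercial solution)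
Product: 7 tert-butyl 2-[2,5-bis(benzyloxy)-3,4-dimethoxyphenyl]acetate
Conditions: Pd(dba)2 (2 mol %), P(t-Bu)3 (2 mol %), THF, rt → 50 °C
Reagents that add atoms: none
Why: Negishi-type α-arylation of a Reformatsky reagent: oxidative addition of 5 to zerovalent palladium bearing the bulky electron-rich phosphine, transmetalation from zinc and reductive elimination form the aryl–CH2 bond under essentially neutral conditions.

Step 5
Reactants: 7 tert-butyl 2-[2,5-bis(benzyloxy)-3,4-dimethoxyphenyl]acetate
Product: 8 2-[2,5-bis(benzyloxy)-3,4-dimethoxyphenyl]acetic acid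
Conditions: TFA/CH2Cl2 (1:4), 0 °C → rt
Reagents that add atoms: none
Why: Acidolysis of the tert-butyl ester with loss of isobutene; short exposure at or below room temperature leaves aryl benzyl ethers intact, and the single free ring position is too crowded for tert-butylation.

Step 6
Reactants: 8 2-[2,5-bis(benzyloxy)-3,4-dimethoxyphenyl]acetic acid; 9 (S)-4-benzyl-1,3-oxazolidin-2-one
Product: 11 (4S)-4-benzyl-3-{2-[2,5-bis(benzyloxy)-3,4-dimethoxyphenyl]acetyl}-1,3-oxazolidin-2-one, via mixed pivalic anhydride 10 (not isolated)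
Conditions: PivCl, Et3N, THF, −20 °C; then LiCl, 9, −20 °C → rt
Reagents that add atoms: pivaloyl chloride, CC(C)(C)C(=O)Cl (acyl group held by 10 only)
Why: N-acylation of the oxazolidinone through a mixed anhydride with LiCl/Et3N activation; the nucleophile attacks the unhindered arylacetyl carbonyl and no strong base touches the acidic benzylic CH2.

Step 7
Reactants: 11 (4S)-4-benzyl-3-{2-[2,5-bis(benzyloxy)-3,4-dimethoxyphenyl]acetyl}-1,3-oxazolidin-2-one; 12 propargyl bromide
Product: 14 (4S)-4-benzyl-3-{(2S)-2-[2,5-bis(benzyloxy)-3,4-dimethoxyphenyl]pent-4-ynoyl}-1,3-oxazolidin-2-one, via sodium (Z)-enolate 13 (not isolated)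
Conditions: NaN(SiMe3)2 (1.05 equiv), THF, −78 °C; then 12 (3 equiv, toluene solution), −78 → −45 °C; AcOH quench cold
Reagents that add atoms: sodium bis(trimethylsilyl)amide, C[Si](C)(C)N([Na])[Si](C)(C)C (sodium held by 13 only)
Why: Evans asymmetric alkylation: the sodium-chelated (Z)-enolate 13 is blocked on one face by the C4 benzyl group of the (S)-auxiliary, so propargyl bromide should enter from the other face and set the future C3 as S, and the minor diastereomer can be removed by chromatography or crystallisation.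

Step 8
Reactants: 14 (4S)-4-benzyl-3-{(2S)-2-[2,5-bis(benzyloxy)-3,4-dimethoxyphenyl]pent-4-ynoyl}-1,3-oxazolidin-2-one
Product: 15 (2S)-2-[2,5-bis(benzyloxy)-3,4-dimethoxyphenyl]pent-4-yn-1-ol
Conditions: LiBH4, MeOH (1 equiv), Et2O/THF, 0 °C
Reagents that add atoms: none
Why: Reductive cleavage of the imide with LiBH4 attacks the exocyclic carbonyl, is not basic enough to enolise the α-aryl centre, leaves alkyne and benzyl ethers alone and returns the auxiliary.

Step 9
Reactants: 15 (2S)-2-[2,5-bis(benzyloxy)-3,4-dimethoxyphenyl]pent-4-yn-1-ol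
Product: 16 (2S)-2-[2,5-bis(benzyloxy)-3,4-dimethoxyphenyl]pent-4-yn-1-yl tert-butyldimethylsilyl ether
Conditions: TBSCl, imidazole, CH2Cl2, rt
Reagents that add atoms: tert-butyldimethylsilyl chloride, CC(C)(C)[Si](C)(C)Cl
Why: Standard silylation of a primary alcohol; the TBS ether stops the carbinol from intercepting ketene or carbene intermediates in step 11 and survives steps 11 and 12.

Step 10
Reactants: 17 methyl vinyl ether; 18 chromium hexacarbonyl
Product: 21 pentacarbonyl[methoxy(1-methoxyvinyl)carbene]chromium, via 1-methoxyvinyllithium 19 (not isolated), via lithium acylchromate 20 (not isolated)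
Conditions: t-BuLi, THF, −78 → 0 °C; Cr(CO)6, Et2O, 0 °C → rt; evaporate; MeOTf, CH2Cl2, 0 °C → rt
Reagents that add atoms: methyl trifluoromethanesulfonate, COS(=O)(=O)C(F)(F)F; tert-butyllithium, [Li]C(C)(C)C (lithium held by 19 and 20 only)
Why: Fischer carbene synthesis: α-lithiation of the enol ether, addition of the vinyllithium to a CO ligand of Cr(CO)6 and O-methylation of the acylate with a hard methylating agent; the α-substituent should stabilise the alkenyl complex as it does in α-alkyl and cyclic α-alkoxy analogues.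

Step 11
Reactants: 16 (2S)-2-[2,5-bis(benzyloxy)-3,4-dimethoxyphenyl]pent-4-yn-1-yl tert-butyldimethylsilyl ether; 21 pentacarbonyl[methoxy(1-methoxyvinyl)carbene]chromium
Product: 23 2-[(2S)-2-[2,5-bis(benzyloxy)-3,4-dimethoxyphenyl]-3-(tert-butyldimethylsilyloxy)propyl]-4,5-dimethoxyphenol, via tricarbonylchromium arene complex 22 (not isolated)
Conditions: 21 (1.5 equiv), degassed THF (0.05 M), 50 °C, argon; then air, Et2O/MeCN, rt
Reagents that add atoms: none
Why: Thermal loss of one cis CO ligand from 21 opens a site for alkyne 16, which inserts into the Cr=C bond so that the alkyne CH bonds to the former carbene carbon (C5–C6), and migratory CO insertion at the substituted alkyne carbon (C4a–C8a) then gives a chromium-bound dienylketene. Ring A closes by 6π-electrocyclisation of this dienylketene between the ketene carbon and the vinyl CH2 (C8–C8a), and tautomerisation of the cyclohexadienone gives the phenol as its Cr(CO)3 complex 22, which air strips to 23. The closest known reaction type is the Dötz benzannulation of α-substituted alkenyl(methoxy)carbene chromium complexes, cyclic α-alkoxyalkenyl ones included, with terminal alkynes. No stereocentre is formed, and the existing one is insulated from the alkyne by a CH2 group and sees only neutral conditions, so it should be carried through unchanged. The step needs insertion with the side chain next to the CO-derived carbon, which the steric contrast between H and CH2R on a terminal alkyne secures, and it needs CO insertion to outrun five-ring formation, which alkenyl chromium complexes in THF favour. The silyl ether keeps the carbinol from trapping the ketene, and the benzyl ethers are inert to zerovalent chromium at this temperature.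

Step 12
Reactants: 23 2-[(2S)-2-[2,5-bis(benzyloxy)-3,4-dimethoxyphenyl]-3-(tert-butyldimethylsilyloxy)propyl]-4,5-dimethoxyphenol
Product: 24 3-[(2S)-2-[2,5-bis(benzyloxy)-3,4-dimethoxyphenyl]-3-(tert-butyldimethylsilyloxy)propyl]-2-hydroxy-5,6-dimethoxybenzaldehyde
Conditions: MgCl2 (anhydrous), Et3N, (CH2O)n, MeCN, reflux; brief cold 1 M HCl work-up
Reagents that add atoms: paraformaldehyde (as formaldehyde), C=O
Why: Casnati–Skattebøl ortho-formylation: formaldehyde is delivered inside a magnesium chelate of the phenol to the only free ortho C–H (C8) and a second formaldehyde takes up the hydride, so ring B, C5 and the alkylated ortho carbon C4a (open to direct oxygen-transfer oxidants) cannot react, and the formyl group serves as a masked C8 hydroxyl that avoids an air-sensitive catechol.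

Step 13
Reactants: 24 3-[(2S)-2-[2,5-bis(benzyloxy)-3,4-dimethoxyphenyl]-3-(tert-butyldimethylsilyloxy)propyl]-2-hydroxy-5,6-dimethoxybenzaldehyde
Product: 25 3-[(2S)-2-[2,5-bis(benzyloxy)-3,4-dimethoxyphenyl]-3-hydroxypropyl]-2-hydroxy-5,6-dimethoxybenzaldehyde
Conditions: HF·pyridine, THF, 0 °C → rt
Reagents that add atoms: none
Why: Fluoride-driven desilylation of a primary TBS ether under weakly acidic conditions that leave the aldehyde, the phenol and the benzyl ethers untouched.

Step 14
Reactants: 25 3-[(2S)-2-[2,5-bis(benzyloxy)-3,4-dimethoxyphenyl]-3-hydroxypropyl]-2-hydroxy-5,6-dimethoxybenzaldehyde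
Product: 26 (3S)-3-[2,5-bis(benzyloxy)-3,4-dimethoxyphenyl]-6,7-dimethoxy-3,4-dihydro-2H-chromene-8-carbaldehyde
Conditions: PPh3, DIAD, THF (0.02 M), 0 °C → rt
Reagents that add atoms: none
Why: Intramolecular Mitsunobu etherification: the acidic salicylaldehyde-type C8a hydroxyl is the only nucleophile and displaces the activated primary carbinol in a 6-exo-tet closure at C2, a carbon that is not stereogenic, so C3 stays S.

Step 15
Reactants: 26 (3S)-3-[2,5-bis(benzyloxy)-3,4-dimethoxyphenyl]-6,7-dimethoxy-3,4-dihydro-2H-chromene-8-carbaldehyde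
Product: 28 (3S)-3-[2,5-bis(benzyloxy)-3,4-dimethoxyphenyl]-6,7-dimethoxy-3,4-dihydro-2H-chromen-8-ol, via aryl formate 27 (not isolated)
Conditions: mCPBA, CH2Cl2, 0 °C → rt; NaHCO3 wash; then K2CO3 (0.2 equiv), MeOH, 0 °C, argon
Reagents that add atoms: 3-chloroperoxybenzoic acid, OOC(=O)c1cccc(Cl)c1
Why: Baeyer–Villiger oxidation of a benzaldehyde flanked by two alkoxy groups, in which the electron-rich aryl group migrates in preference to hydrogen, followed by methanolysis of the labile formate to unveil the C8 hydroxyl.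

Step 16
Reactants: 28 (3S)-3-[2,5-bis(benzyloxy)-3,4-dimethoxyphenyl]-6,7-dimethoxy-3,4-dihydro-2H-chromen-8-ol
Product: 30 5-[(3S)-8-hydroxy-6,7-dimethoxy-3,4-dihydro-2H-chromen-3-yl]-2,3-dimethoxycyclohexa-2,5-diene-1,4-dione, via ring B hydroquinone 29 (not isolated)
Conditions: H2 (1 atm), Pd/C, EtOAc, rt; filter under argon; then Ag2O, Na2SO4, EtOAc, 0 °C → rt
Reagents that add atoms: none
Why: Hydrogenolysis of both aryl benzyl ethers followed by two-electron oxidation of the 1,4-hydroquinone with Ag2O, which should act on ring B because a hydroquinone is oxidised far more easily than the lone ring A phenol, while C3 is not involved.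

Compound list
1 | 2,3-dimethoxyphenol | COc1cccc(O)c1OC | starting material
2 | 2,3-dimethoxy-1,4-benzoquinone | COC1=C(OC)C(=O)C=CC1=O | intermediate
3 | 2,3-dimethoxybenzene-1,4-diol | COc1c(O)ccc(O)c1OC | intermediate
4 | 1,4-bis(benzyloxy)-2,3-dimethoxybenzene | COc1c(OCc2ccccc2)ccc(OCc2ccccc2)c1OC | intermediate
5 | 1-bromo-2,5-bis(benzyloxy)-3,4-dimethoxybenzene | Brc1cc(OCc2ccccc2)c(OC)c(OC)c1OCc1ccccc1 | intermediate
6 | (2-tert-butoxy-2-oxoethyl)zinc chloride | CC(C)(C)OC(=O)C[Zn]Cl | starting material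
7 | tert-butyl 2-[2,5-bis(benzyloxy)-3,4-dimethoxyphenyl]acetate | CC(C)(C)OC(=O)Cc1cc(OCc2ccccc2)c(OC)c(OC)c1OCc1ccccc1 | intermediate
8 | 2-[2,5-bis(benzyloxy)-3,4-dimethoxyphenyl]acetic acid | OC(=O)Cc1cc(OCc2ccccc2)c(OC)c(OC)c1OCc1ccccc1 | intermediate
9 | (S)-4-benzyl-1,3-oxazolidin-2-one | O=C1N[C@@H](Cc2ccccc2)CO1 | starting material
10 | 2-[2,5-bis(benzyloxy)-3,4-dimethoxyphenyl]acetic pivalic anhydride | CC(C)(C)C(=O)OC(=O)Cc1cc(OCc2ccccc2)c(OC)c(OC)c1OCc1ccccc1 | intermediate
11 | (4S)-4-benzyl-3-{2-[2,5-bis(benzyloxy)-3,4-dimethoxyphenyl]acetyl}-1,3-oxazolidin-2-one | O=C(Cc1cc(OCc2ccccc2)c(OC)c(OC)c1OCc1ccccc1)N1[C@@H](Cc2ccccc2)COC1=O | intermediate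
12 | propargyl bromide | C#CCBr | starting material
13 | sodium (Z)-enolate of 11 | [Na+].[O-]/C(=C\c1cc(OCc2ccccc2)c(OC)c(OC)c1OCc1ccccc1)N1[C@@H](Cc2ccccc2)COC1=O | intermediate
14 | (4S)-4-benzyl-3-{(2S)-2-[2,5-bis(benzyloxy)-3,4-dimethoxyphenyl]pent-4-ynoyl}-1,3-oxazolidin-2-one | C#CC[C@H](C(=O)N1[C@@H](Cc2ccccc2)COC1=O)c1cc(OCc2ccccc2)c(OC)c(OC)c1OCc1ccccc1 | intermediate
15 | (2S)-2-[2,5-bis(benzyloxy)-3,4-dimethoxyphenyl]pent-4-yn-1-ol | C#CC[C@H](CO)c1cc(OCc2ccccc2)c(OC)c(OC)c1OCc1ccccc1 | intermediate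
16 | (2S)-2-[2,5-bis(benzyloxy)-3,4-dimethoxyphenyl]pent-4-yn-1-yl tert-butyldimethylsilyl ether | C#CC[C@H](CO[Si](C)(C)C(C)(C)C)c1cc(OCc2ccccc2)c(OC)c(OC)c1OCc1ccccc1 | intermediate
17 | methyl vinyl ether | COC=C | starting material
18 | chromium hexacarbonyl | O=C=[Cr](=C=O)(=C=O)(=C=O)(=C=O)=C=O | starting material
19 | 1-methoxyvinyllithium | [Li]C(=C)OC | intermediate
20 | lithium pentacarbonyl[(1-methoxyvinyl)oxidocarbene]chromate | [Li+].[O-]C(C(OC)=C)=[Cr](=C=O)(=C=O)(=C=O)(=C=O)=C=O | intermediate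
21 | pentacarbonyl[methoxy(1-methoxyvinyl)carbene]chromium | COC(C(OC)=C)=[Cr](=C=O)(=C=O)(=C=O)(=C=O)=C=O | intermediate
22 | tricarbonyl(η6-ring A)chromium complex of 23 | COc1cc(C[C@H](CO[Si](C)(C)C(C)(C)C)c2cc(OCc3ccccc3)c(OC)c(OC)c2OCc2ccccc2)c(O)cc1OC.O=C=[Cr](=C=O)=C=O | intermediate
23 | 2-[(2S)-2-[2,5-bis(benzyloxy)-3,4-dimethoxyphenyl]-3-(tert-butyldimethylsilyloxy)propyl]-4,5-dimethoxyphenol | COc1cc(C[C@H](CO[Si](C)(C)C(C)(C)C)c2cc(OCc3ccccc3)c(OC)c(OC)c2OCc2ccccc2)c(O)cc1OC | intermediate
24 | 3-[(2S)-2-[2,5-bis(benzyloxy)-3,4-dimethoxyphenyl]-3-(tert-butyldimethylsilyloxy)propyl]-2-hydroxy-5,6-dimethoxybenzaldehyde | COc1cc(C[C@H](CO[Si](C)(C)C(C)(C)C)c2cc(OCc3ccccc3)c(OC)c(OC)c2OCc2ccccc2)c(O)c(C=O)c1OC | intermediate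
25 | 3-[(2S)-2-[2,5-bis(benzyloxy)-3,4-dimethoxyphenyl]-3-hydroxypropyl]-2-hydroxy-5,6-dimethoxybenzaldehyde | COc1cc(C[C@H](CO)c2cc(OCc3ccccc3)c(OC)c(OC)c2OCc2ccccc2)c(O)c(C=O)c1OC | intermediate
26 | (3S)-3-[2,5-bis(benzyloxy)-3,4-dimethoxyphenyl]-6,7-dimethoxy-3,4-dihydro-2H-chromene-8-carbaldehyde | COc1cc2C[C@H](COc2c(C=O)c1OC)c1cc(OCc2ccccc2)c(OC)c(OC)c1OCc1ccccc1 | intermediate
27 | (3S)-3-[2,5-bis(benzyloxy)-3,4-dimethoxyphenyl]-6,7-dimethoxy-3,4-dihydro-2H-chromen-8-yl formate | COc1cc2C[C@H](COc2c(OC=O)c1OC)c1cc(OCc2ccccc2)c(OC)c(OC)c1OCc1ccccc1 | intermediate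
28 | (3S)-3-[2,5-bis(benzyloxy)-3,4-dimethoxyphenyl]-6,7-dimethoxy-3,4-dihydro-2H-chromen-8-ol | COc1cc2C[C@H](COc2c(O)c1OC)c1cc(OCc2ccccc2)c(OC)c(OC)c1OCc1ccccc1 | intermediate
29 | 5-[(3S)-8-hydroxy-6,7-dimethoxy-3,4-dihydro-2H-chromen-3-yl]-2,3-dimethoxybenzene-1,4-diol | COc1cc2C[C@H](COc2c(O)c1OC)c1cc(O)c(OC)c(OC)c1O | intermediate
30 | 5-[(3S)-8-hydroxy-6,7-dimethoxy-3,4-dihydro-2H-chromen-3-yl]-2,3-dimethoxycyclohexa-2,5-diene-1,4-dione | COC1=C(OC)C(=O)C([C@H]2COc3c(cc(OC)c(OC)c3O)C2)=CC1=O | target

Total step count: 16. Longest linear sequence: 15 (steps 1–9 and 11–16); step 10 is a one-step side branch.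

Steps most likely to fail

1. Step 11.
- What may go wrong: the carbene complex may decay thermally faster than it loses CO productively. The terminal alkyne may oligomerise at chromium. The vinylcarbene intermediate may cyclise without CO insertion. The electron-rich phenol may be over-oxidised during demetalation.
- Fallback: ring A is bought instead of built. The fallback sets out from imide 11 and comes back at phenol 23. The sodium enolate 13 would be alkylated (Evans alkylation, same facial control) with purchased 1-bromo-2-(bromomethyl)-4,5-dimethoxybenzene F1 to give the benzylated imide F2. LiBH4 reduction would give the bromo alcohol F3, and TBSCl/imidazole would give the bromo silyl ether F4. Miyaura borylation (B2pin2, PdCl2(dppf), KOAc, dioxane, 90 °C) would give the pinacol boronate F5. NaBO3·4H2O in THF/H2O would then oxidise the C–B bond to the phenol 23.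

2. Step 7.
- What may go wrong: the stabilised, ortho-substituted aryl enolate may alkylate too slowly at the temperatures at which it survives. The acidic α-aryl imide product may epimerise through proton exchange with unreacted enolate, which would erode the only stereocentre.
- Fallback: the centre is set by catalysis instead of an auxiliary. The fallback sets out from bromide 5 and comes back at alcohol 15. Bromine–lithium exchange (n-BuLi, THF, −78 °C), B(Oi-Pr)3 and mild acid would give the arylboronic acid F6. Hayashi–Miyaura addition to 2(5H)-furanone follows (Rh(acac)(C2H4)2, (S)-BINAP, dioxane/H2O, 100 °C). The ligand antipode is the one that the accepted facial model for cyclic acceptors assigns to the S product, and the addition would give the β-aryl lactone F7. i-Bu2AlH (CH2Cl2, −78 °C) would give the lactol F8. Seyferth–Gilbert homologation with the Ohira–Bestmann reagent (K2CO3, MeOH) would convert its open hydroxy aldehyde form into 15.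

3. Step 16.
- What may go wrong: one-electron oxidation of the electron-rich ring A phenol, followed by phenoxyl coupling, may compete with hydroquinone oxidation on the silver oxide surface.
- Fallback: the C8 hydroxyl is unmasked last. The fallback sets out from aryl formate 27, isolated after the peracid stage of step 15, and comes back at target 30. Hydrogenolysis (H2, Pd/C, EtOAc) would give the formate hydroquinone F9. Ag2O would then give the formate quinone F10 while ring A holds no free phenol. Brief methanolysis of the labile aryl formate (KHCO3, MeOH, 0 °C) would release 30.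

Further compounds
F1 | step 11 | 1-bromo-2-(bromomethyl)-4,5-dimethoxybenzene (purchased) | COc1cc(Br)c(CBr)cc1OC
F2 | step 11 | (4S)-4-benzyl-3-{(2S)-2-[2,5-bis(benzyloxy)-3,4-dimethoxyphenyl]-3-(2-bromo-4,5-dimethoxyphenyl)propanoyl}-1,3-oxazolidin-2-one | COc1cc(Br)c(C[C@H](C(=O)N2[C@@H](Cc3ccccc3)COC2=O)c2cc(OCc3ccccc3)c(OC)c(OC)c2OCc2ccccc2)cc1OC
F3 | step 11 | (2S)-2-[2,5-bis(benzyloxy)-3,4-dimethoxyphenyl]-3-(2-bromo-4,5-dimethoxyphenyl)propan-1-ol | COc1cc(Br)c(C[C@H](CO)c2cc(OCc3ccccc3)c(OC)c(OC)c2OCc2ccccc2)cc1OC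
F4 | step 11 | (2S)-2-[2,5-bis(benzyloxy)-3,4-dimethoxyphenyl]-3-(2-bromo-4,5-dimethoxyphenyl)propyl tert-butyldimethylsilyl ether | COc1cc(Br)c(C[C@H](CO[Si](C)(C)C(C)(C)C)c2cc(OCc3ccccc3)c(OC)c(OC)c2OCc2ccccc2)cc1OC
F5 | step 11 | (2S)-2-[2,5-bis(benzyloxy)-3,4-dimethoxyphenyl]-3-[4,5-dimethoxy-2-(4,4,5,5-tetramethyl-1,3,2-dioxaborolan-2-yl)phenyl]propyl tert-butyldimethylsilyl ether | COc1cc(B2OC(C)(C)C(C)(C)O2)c(C[C@H](CO[Si](C)(C)C(C)(C)C)c2cc(OCc3ccccc3)c(OC)c(OC)c2OCc2ccccc2)cc1OC
F6 | step 7 | [2,5-bis(benzyloxy)-3,4-dimethoxyphenyl]boronic acid | OB(O)c1cc(OCc2ccccc2)c(OC)c(OC)c1OCc1ccccc1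
F7 | step 7 | (4S)-4-[2,5-bis(benzyloxy)-3,4-dimethoxyphenyl]oxolan-2-one | O=C1C[C@H](CO1)c1cc(OCc2ccccc2)c(OC)c(OC)c1OCc1ccccc1
F8 | step 7 | (4S)-4-[2,5-bis(benzyloxy)-3,4-dimethoxyphenyl]oxolan-2-ol (anomer mixture) | OC1C[C@H](CO1)c1cc(OCc2ccccc2)c(OC)c(OC)c1OCc1ccccc1
F9 | step 16 | (3S)-3-(2,5-dihydroxy-3,4-dimethoxyphenyl)-6,7-dimethoxy-3,4-dihydro-2H-chromen-8-yl formate | COc1cc2C[C@H](COc2c(OC=O)c1OC)c1cc(O)c(OC)c(OC)c1O
F10 | step 16 | (3S)-3-(4,5-dimethoxy-3,6-dioxocyclohexa-1,4-dien-1-yl)-6,7-dimethoxy-3,4-dihydro-2H-chromen-8-yl formate | COC1=C(OC)C(=O)C([C@H]2COc3c(cc(OC)c(OC)c3OC=O)C2)=CC1=O
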